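**Retrosynthetic overview**

1. Dihydrobenzofuran O–C(aryl) bond of target 5 ⇒ chalcane-flavan dimer 3; the ring closes by dehydration through cyclic hemiketal 4, with retention at the carbinol carbon.
2. Benzylic C–C-8 bond of 3 ⇒ (+)-catechin 1 as C-8 nucleophile plus p-quinone methide 2, the ring-opened form of a second molecule of 1.
3. Both disconnections are run forward in one flask without protecting groups: 1 + 1 → 2 → 3 → 4 → 5.
4. Ring order: the three rings of the flavan unit come intact from 1; the pyran ring of the second molecule is opened first and its atoms are re-closed last as the five-membered dihydrobenzofuran ring, the only ring formed.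

Assumption: (+)-catechin is used as its commercial hydrate; "upper unit" is the molecule that becomes the dihydrobenzofuran and "lower unit" the one that stays a flavan.

**Route**

Step 1
Reactants: 1 (+)-catechin (two molecules: one as electrophile precursor, one as C-8 nucleophile)
Product: 5 target dihydrobenzofuran-flavan dimer, via quinone methide 2 (not isolated), via chalcane-flavan dimer 3 (not isolated), via hemiketal 4 (not isolated)
Conditions: degassed H2O, NaOAc/AcOH buffer (50 mM, pH 5.5), 0.3 M in 1, Ar, sealed tube, 120 °C, 4 h; then AcOH to 10% v/v, 110 °C, 3 h (same flask); MCI-gel CHP20P, Sephadex LH-20, then preparative ODS HPLC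
Reagents that add atoms: none
Why: Proposed new method: a one-flask, protecting-group-free dimerisation and ring contraction in which 1 first opens thermally at the C-2–O-1 bond to the p-quinone methide 2 (the pathway behind the thermal C-2 epimerisation of flavan-3-ols), C-8 of a second molecule of 1 then adds to the methide carbon (Friedel–Crafts-type 1,6-addition) anti to the trihydroxybenzyl arm in the conformer whose C-3 hydrogen eclipses the methide (allylic 1,3-strain control by the untouched carbinol centre), which is net inversion at the former C-2 and sets the benzylic R centre of 3, and the carbinol oxygen of 3 finally adds 5-exo to the carbonyl of the 2,4-dienone tautomer of the freed phloroglucinol ring to give hemiketal 4, which loses water and re-aromatises, so that no bond to the carbinol carbon is broken and the 3S centre of catechin becomes the 2S dihydrobenzofuran centre with retention; the closest known reaction types are quinone-methide alkylation of phloroglucinol-type arenes and the acid-catalysed etherification of phloroglucinol by alcohols through its keto tautomer.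

**Compound list**

1 | (+)-catechin, (2R,3S)-2-(3,4-dihydroxyphenyl)chromane-3,5,7-triol | Oc1cc(O)c2c(c1)O[C@H](c1ccc(O)c(O)c1)[C@@H](O)C2 | starting material
2 | ring-opened p-quinone methide of 1, 2-hydroxy-4-[(2S)-2-hydroxy-3-(2,4,6-trihydroxyphenyl)propylidene]cyclohexa-2,5-dien-1-one (alkene geometry not fixed) | O=C1C=CC(=C[C@@H](O)Cc2c(O)cc(O)cc2O)C=C1O | intermediate
3 | chalcane-flavan dimer, (2R,3S)-2-(3,4-dihydroxyphenyl)-8-[(1R,2S)-1-(3,4-dihydroxyphenyl)-2-hydroxy-3-(2,4,6-trihydroxyphenyl)propyl]chromane-3,5,7-triol | Oc1cc(O)c(C[C@H](O)[C@H](c2ccc(O)c(O)c2)c2c(O)cc(O)c3c2O[C@H](c2ccc(O)c(O)c2)[C@@H](O)C3)c(O)c1 | intermediate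
4 | cyclic hemiketal of 3: the carbinol oxygen is bonded to C-2 of the free phloroglucinol ring in its 2,4-dienone form, giving a (2S)-2-substituted 2,3,7,7a-tetrahydro-1-benzofuran-4,6,7a-triol unit; hemiketal carbon 7a not specified, the other four centres as in 3 | OC1=CC(O)=C2C(O)(C1)O[C@H]([C@H](c1ccc(O)c(O)c1)c1c(O)cc(O)c3c1O[C@H](c1ccc(O)c(O)c1)[C@@H](O)C3)C2 | intermediate
5 | target, (2R,3S)-2-(3,4-dihydroxyphenyl)-8-[(R)-[(2S)-4,6-dihydroxy-2,3-dihydro-1-benzofuran-2-yl](3,4-dihydroxyphenyl)methyl]chromane-3,5,7-triol (gambiriin-B-type dimer) | Oc1cc(O)c2c(c1)O[C@H]([C@H](c1ccc(O)c(O)c1)c1c(O)cc(O)c3c1O[C@H](c1ccc(O)c(O)c1)[C@@H](O)C3)C2 | target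

**Totals and risks**

Total step count: 1. Longest linear sequence: 1.

The route has one step, so step 1 is the only step that can be named as likely to fail.

Step 1 is expected to give the dimer in only about 5–10% on consumed 1. Unchanged 1 and its C-2 epimer are recovered from the MCI-gel column and recycled, since both give the same 2. Any 3 that has not closed is returned to the AcOH stage. The competing paths are:
- attack through C-6 instead of C-8;
- attack on the other face of the methide;
- further oligomerisation;
- C-2 epimerisation of the flavan unit;
- closure of the carbinol oxygen onto C-7 of the flavan ring A instead of the free phloroglucinol ring.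

The fallback decouples the two bond formations and moves the isomer separation to an earlier compound. It sets out from 1 and makes the chalcane-flavan dimer 3 under acid catalysis (0.1 M HCl in 1,4-dioxane/H2O 1:1, 70 °C, stopped at about 30% conversion). Here the electrophile is the protonated quinone methide, and at this temperature little ring closure is expected. Compound 3 is isolated on Sephadex LH-20 and reversed-phase silica and freed from its C-6-linked and benzylic isomers at this stage. The five-membered ring is then closed in a separate flask (degassed 10% aqueous AcOH, Ar, 110 °C) under conditions tuned only for the hemiketal dehydration, and the route is re-entered at 5. No compound outside the list is made (F0).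

**Further compounds**

F0 | step 1 | none | none
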